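## Retrosynthetic overview

1. The last C–C bond is C4 (upper unit) to C6 (lower unit): a silver-promoted Friedel–Crafts union of the upper 4-sulfide 15 with the lower unit 8, anti to the 3-benzoate (3,4-trans); ester cleavage and hydrogenolysis follow.
2. Ring C of the upper unit (O1, C2, C3, C4, C4a, C8a) is disconnected at C3–C4 and O1–C2: an oxa-[4+2] of the 4-methoxy ortho-quinone methide from aldehyde 2 with the (Z)-enol benzoate 11. C4 leaves this step as a methyl ether, a temporary oxidation level that steps 8 and 9 exchange for the lower unit.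
3. Enabling feature: on ring A the phenol oxygen O1 (on C8a) is ortho to C4a, which carries the benzylic C4, so a salicylaldehyde is a latent heterodiene O1=C8a–C4a=C4. The para oxygen of ring B makes C2 the cation-stabilising end of the dienophile and fixes the regiochemistry.
4. Ring C of the lower unit comes from the same aldehyde 2 by the same cycloaddition (benzyl alcohol, enol benzoate 5), all-cis, with the C4 oxygen kept to the end as a benzyl ether.
5. Order of ring formation: rings A and B are bought as arenes; lower ring C (step 4); upper ring C (step 7), the last ring closed.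

Key step: step 7

Remark on the chemistry: the sense of induction of the chiral acid cannot be predicted; whichever antipode gives the 2R,3R series in a pilot run of step 4 would be used in steps 4 and 7.

## Route

Step 1
Reactants: 1 2,3,4-trihydroxybenzaldehyde
Product: 2 3,4-bis(benzyloxy)-2-hydroxybenzaldehyde
Conditions: BnBr (2.1 equiv), K2CO3 (2.2 equiv), DMF, 0 °C to rt
Reagents that add atoms: benzyl bromide, BrCc1ccccc1
Why: Williamson etherification; the 2-OH is hydrogen-bonded to the formyl group and is the least nucleophilic phenol, so two equivalents of benzyl bromide should alkylate O4 and O3 only.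

Step 2
Reactants: 3 4-(benzyloxy)benzaldehyde
Product: 4 1-(benzyloxy)-4-ethynylbenzene
Conditions: dimethyl (1-diazo-2-oxopropyl)phosphonate, K2CO3, MeOH, rt
Reagents that add atoms: dimethyl (1-diazo-2-oxopropyl)phosphonate (Ohira–Bestmann reagent), CC(=O)C(=[N+]=[N-])P(=O)(OC)OC
Why: Seyferth–Gilbert homologation with the Ohira–Bestmann reagent turns the aldehyde into the terminal alkyne under mild base that leaves the benzyl ether untouched.

Step 3
Reactants: 4 1-(benzyloxy)-4-ethynylbenzene
Product: 5 (Z)-2-[4-(benzyloxy)phenyl]ethenyl benzoate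
Conditions: PhCO2H, Ru(2-methylallyl)2(Ph2P(CH2)4PPh2) (1 mol %), toluene, 65 °C
Reagents that add atoms: benzoic acid, OC(=O)c1ccccc1
Why: Ruthenium-catalysed anti-Markovnikov hydro-oxycarbonylation of a terminal alkyne runs through a vinylidene complex and should give the (Z)-enol ester, whose geometry later becomes the 2,3-cis relationship.

Step 4
Reactants: 2 3,4-bis(benzyloxy)-2-hydroxybenzaldehyde; 5 (Z)-2-[4-(benzyloxy)phenyl]ethenyl benzoate
Product: 8 (2R,3R,4R)-4,7,8-tris(benzyloxy)-2-[4-(benzyloxy)phenyl]chroman-3-yl benzoate (all-cis lower unit), via dibenzyl acetal 6 (not isolated), via ortho-quinone methide 7 (not isolated)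
Conditions: BnOH (3 equiv), chiral imidodiphosphoric acid from 3,3'-bis(2,4,6-triethylphenyl)-BINOL (5 mol %, the enantiomer that gives the 2R,3R series), 5 Å molecular sieves, toluene, −20 °C
Reagents that add atoms: benzyl alcohol, OCc1ccccc1
Why: Proposed new method: the chiral acid should turn 2 and benzyl alcohol into acetal 6 and then, by loss of benzyl alcohol, into the ion-paired 4-benzyloxy ortho-quinone methide 7, which adds the Z-enol benzoate 5 in an endo inverse-demand oxa-[4+2] (benzoyloxy-bearing carbon to C4, O1 to the benzylic carbon), so that the Z geometry gives 2,3-cis, the endo approach gives 3,4-cis and the chiral anion sets 2R,3R,4R; the closest known reactions are the Lewis acid-catalysed synthesis of cis-4-alkoxy-2-arylchromans from salicylaldehydes, orthoformates and styrenes and the imidodiphosphoric acid-catalysed asymmetric cycloaddition of salicylaldehyde-derived mixed acetals with tethered alkenes.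

Step 5
Reactants: 9 3,4-bis(benzyloxy)benzaldehyde
Product: 10 1,2-bis(benzyloxy)-4-ethynylbenzene
Conditions: dimethyl (1-diazo-2-oxopropyl)phosphonate, K2CO3, MeOH, rt
Reagents that add atoms: dimethyl (1-diazo-2-oxopropyl)phosphonate (Ohira–Bestmann reagent), CC(=O)C(=[N+]=[N-])P(=O)(OC)OC
Why: Seyferth–Gilbert homologation as in step 2, on the catechol-derived aldehyde.

Step 6
Reactants: 10 1,2-bis(benzyloxy)-4-ethynylbenzene
Product: 11 (Z)-2-[3,4-bis(benzyloxy)phenyl]ethenyl benzoate
Conditions: PhCO2H, Ru(2-methylallyl)2(Ph2P(CH2)4PPh2) (1 mol %), toluene, 65 °C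
Reagents that add atoms: benzoic acid, OC(=O)c1ccccc1
Why: Ruthenium-catalysed anti-Markovnikov, Z-selective addition of the acid to the alkyne as in step 3.

Step 7
Reactants: 2 3,4-bis(benzyloxy)-2-hydroxybenzaldehyde; 11 (Z)-2-[3,4-bis(benzyloxy)phenyl]ethenyl benzoate
Product: 14 (2R,3R,4R)-7,8-bis(benzyloxy)-2-[3,4-bis(benzyloxy)phenyl]-4-methoxychroman-3-yl benzoate (all-cis), via dimethyl acetal 12 (not isolated), via ortho-quinone methide 13 (not isolated)
Conditions: HC(OMe)3 (1.5 equiv), chiral imidodiphosphoric acid from 3,3'-bis(2,4,6-triethylphenyl)-BINOL (5 mol %, the enantiomer that gives the 2R,3R series), 4 Å molecular sieves, toluene, −20 °C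
Reagents that add atoms: trimethyl orthoformate, COC(OC)OC
Why: Proposed new method: acid-catalysed acetalisation of 2 and loss of methanol should give the 4-methoxy ortho-quinone methide 13 (O1=C8a–C4a=C4), held by the chiral imidodiphosphate as a phenol/oxocarbenium ion pair, and 13 should add the Z-enol benzoate 11 in an inverse-demand oxa-[4+2] in which the benzoyloxy-bearing carbon, which has the largest HOMO coefficient because the para-benzyloxy aryl group outweighs the weakly donating acyloxy group, bonds to C4 while the benzylic carbon is captured by O1. The closest known reactions are the Lewis acid-catalysed three-component synthesis of cis-2-aryl-4-alkoxychromans from salicylaldehydes, orthoformates and styrenes and the imidodiphosphoric acid-catalysed asymmetric cycloaddition of salicylaldehyde-derived mixed acetals with tethered alkenes; new here is the intermolecular, enantioselective use with an enol ester. Ring C of the upper unit is closed as one six-membered ring by an intermolecular [4+2] heterocycloaddition that forms C3–C4 and O1–C2. C2 and C3 should come out cis because the Z geometry of 11 is transferred suprafacially, and if the bond formation turns stepwise the benzoate carbonyl should trap the C2 cation as a cis-dioxolanylium ion that O1 opens with inversion, which leads to the same cis product; C4 is set cis by the endo transition state but is not needed later; the 2R,3R configuration is set by the chiral anion. The step needs regioselectivity (secured by the 4-benzyloxy group of ring B), cis-stereospecificity (low temperature, non-polar solvent, participating benzoate), enantiofacial selectivity (catalyst) and chemoselectivity for the dienophile over the arenes present (11 is the strongest π-nucleophile in the flask).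

Step 8
Reactants: 14 (2R,3R,4R)-7,8-bis(benzyloxy)-2-[3,4-bis(benzyloxy)phenyl]-4-methoxychroman-3-yl benzoate
Product: 15 (2R,3S,4S)-4-(benzylsulfanyl)-7,8-bis(benzyloxy)-2-[3,4-bis(benzyloxy)phenyl]chroman-3-yl benzoate (2,3-cis-3,4-trans)
Conditions: BnSH (5 equiv), BF3·OEt2 (0.3 equiv), CH2Cl2, −78 to −30 °C
Reagents that add atoms: benzyl mercaptan (phenylmethanethiol), SCc1ccccc1
Why: Lewis acid ionisation of the benzylic C4 ether gives a cation bridged by the 3-benzoate, which the thiol opens from the opposite face, so the 3,4-trans sulfide should form whatever the C4 configuration of 14 (thiolysis of a 4-oxygenated flavan).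

Step 9
Reactants: 15 (2R,3S,4S)-4-(benzylsulfanyl)-7,8-bis(benzyloxy)-2-[3,4-bis(benzyloxy)phenyl]chroman-3-yl benzoate; 8 (2R,3R,4R)-4,7,8-tris(benzyloxy)-2-[4-(benzyloxy)phenyl]chroman-3-yl benzoate
Product: 16 fully protected dimer: lower unit 8 carrying at C6 the (2R,3R)-3-(benzoyloxy)-7,8-bis(benzyloxy)-2-[3,4-bis(benzyloxy)phenyl]chroman-4-yl group, bonded through C4 trans to its 3-benzoate (spatial arrangement of the target)
Conditions: 8 (2.5 equiv), AgBF4 (1.5 equiv), 2,6-di-tert-butyl-4-methylpyridine (2 equiv), 4 Å molecular sieves, CH2Cl2, −40 to 0 °C, dark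
Reagents that add atoms: none
Why: Thiophilic activation of the C4 sulfide regenerates the benzoate-bridged C4 cation, and Friedel–Crafts attack by C6 of 8 (ortho to O7 and para to O1, the most activated and least hindered position of the lower ring A) anti to the 3-benzoate should set the upper C4 centre 3,4-trans, while the lower C4 benzyl ether and the esters are inert to the soft promoter and the hindered base takes up the acid.

Step 10
Reactants: 16 fully protected dimer
Product: 17 octabenzyl ether of the target: dimer with free upper 3-OH and lower 3-OH, seven aryl benzyl ethers and the lower C4 benzyl ether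
Conditions: NaOMe (0.5 equiv), MeOH/THF, 40 °C
Reagents that add atoms: none
Why: Zemplén-type transesterification should remove both benzoates without touching benzyl ethers or stereocentres.

Step 11
Reactants: 17 octabenzyl ether of the target
Product: 18 (2R,3R,4R)-2-(4-hydroxyphenyl)-6-[(2R,3R,4S)-2-(3,4-dihydroxyphenyl)-3,7,8-trihydroxychroman-4-yl]chroman-3,4,7,8-tetrol (CNP0174688.1)
Conditions: H2 (1 atm), Pd(OH)2/C, THF/MeOH, rt
Reagents that add atoms: none
Why: Hydrogenolysis should cleave the seven aryl benzyl ethers and the lower C4 benzyl ether at their O–CH2Ph bonds under neutral conditions, leaving all six stereocentres untouched.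

## Compound list

1 | 2,3,4-trihydroxybenzaldehyde | O=Cc1ccc(O)c(O)c1O | starting material
2 | 3,4-bis(benzyloxy)-2-hydroxybenzaldehyde | O=Cc1ccc(OCc2ccccc2)c(OCc2ccccc2)c1O | intermediate
3 | 4-(benzyloxy)benzaldehyde | O=Cc1ccc(OCc2ccccc2)cc1 | starting material
4 | 1-(benzyloxy)-4-ethynylbenzene | C#Cc1ccc(OCc2ccccc2)cc1 | intermediate
5 | (Z)-2-[4-(benzyloxy)phenyl]ethenyl benzoate | O=C(O/C=C\c1ccc(OCc2ccccc2)cc1)c1ccccc1 | intermediate
6 | 3,4-bis(benzyloxy)-2-hydroxybenzaldehyde dibenzyl acetal | Oc1c(C(OCc2ccccc2)OCc2ccccc2)ccc(OCc2ccccc2)c1OCc1ccccc1 | intermediate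
7 | (E)-2,3-bis(benzyloxy)-6-[(benzyloxy)methylidene]cyclohexa-2,4-dien-1-one (4-benzyloxy ortho-quinone methide) | O=C1C(OCc2ccccc2)=C(OCc2ccccc2)C=C/C1=C\OCc1ccccc1 | intermediate
8 | (2R,3R,4R)-4,7,8-tris(benzyloxy)-2-[4-(benzyloxy)phenyl]chroman-3-yl benzoate | c1ccccc1COc1ccc([C@H]2Oc3c(ccc(OCc4ccccc4)c3OCc3ccccc3)[C@@H](OCc3ccccc3)[C@H]2OC(=O)c2ccccc2)cc1 | intermediate
9 | 3,4-bis(benzyloxy)benzaldehyde | O=Cc1ccc(OCc2ccccc2)c(OCc2ccccc2)c1 | starting material
10 | 1,2-bis(benzyloxy)-4-ethynylbenzene | C#Cc1ccc(OCc2ccccc2)c(OCc2ccccc2)c1 | intermediate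
11 | (Z)-2-[3,4-bis(benzyloxy)phenyl]ethenyl benzoate | O=C(O/C=C\c1ccc(OCc2ccccc2)c(OCc2ccccc2)c1)c1ccccc1 | intermediate
12 | 3,4-bis(benzyloxy)-2-hydroxybenzaldehyde dimethyl acetal | COC(OC)c1ccc(OCc2ccccc2)c(OCc2ccccc2)c1O | intermediate
13 | (E)-2,3-bis(benzyloxy)-6-(methoxymethylidene)cyclohexa-2,4-dien-1-one (4-methoxy ortho-quinone methide) | O=C1C(OCc2ccccc2)=C(OCc2ccccc2)C=C/C1=C\OC | intermediate
14 | (2R,3R,4R)-7,8-bis(benzyloxy)-2-[3,4-bis(benzyloxy)phenyl]-4-methoxychroman-3-yl benzoate | CO[C@@H]1c2ccc(OCc3ccccc3)c(OCc3ccccc3)c2O[C@H](c2ccc(OCc3ccccc3)c(OCc3ccccc3)c2)[C@@H]1OC(=O)c1ccccc1 | intermediate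
15 | (2R,3S,4S)-4-(benzylsulfanyl)-7,8-bis(benzyloxy)-2-[3,4-bis(benzyloxy)phenyl]chroman-3-yl benzoate | C(c1ccccc1)S[C@H]1c2ccc(OCc3ccccc3)c(OCc3ccccc3)c2O[C@H](c2ccc(OCc3ccccc3)c(OCc3ccccc3)c2)[C@@H]1OC(=O)c1ccccc1 | intermediate
16 | fully protected dimer (upper 3-O-benzoate, lower 3-O-benzoate, lower 4-O-benzyl, seven aryl benzyl ethers; upper unit 2,3-cis-3,4-trans, lower unit all-cis) | c1ccccc1COc1ccc([C@H]2Oc3c(cc([C@H]4c5ccc(OCc6ccccc6)c(OCc6ccccc6)c5O[C@H](c5ccc(OCc6ccccc6)c(OCc6ccccc6)c5)[C@@H]4OC(=O)c4ccccc4)c(OCc4ccccc4)c3OCc3ccccc3)[C@@H](OCc3ccccc3)[C@H]2OC(=O)c2ccccc2)cc1 | intermediate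
17 | octabenzyl ether of the target (free upper 3-OH and lower 3-OH) | c1ccccc1COc1ccc([C@H]2Oc3c(cc([C@H]4c5ccc(OCc6ccccc6)c(OCc6ccccc6)c5O[C@H](c5ccc(OCc6ccccc6)c(OCc6ccccc6)c5)[C@@H]4O)c(OCc4ccccc4)c3OCc3ccccc3)[C@@H](OCc3ccccc3)[C@H]2O)cc1 | intermediate
18 | (2R,3R,4R)-2-(4-hydroxyphenyl)-6-[(2R,3R,4S)-2-(3,4-dihydroxyphenyl)-3,7,8-trihydroxychroman-4-yl]chroman-3,4,7,8-tetrol | Oc1ccc([C@H]2Oc3c(cc([C@H]4c5ccc(O)c(O)c5O[C@H](c5ccc(O)c(O)c5)[C@@H]4O)c(O)c3O)[C@@H](O)[C@H]2O)cc1 | target

## Step count and risks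

Total step count: 11. Longest linear sequence: 7 steps (steps 5, 6, 7, 8, 9, 10, 11).

Steps most likely to fail:

**Step 7 (key step).** The bond formation may become stepwise through a long-lived open benzylic cation, so that the Z geometry leaks to the 2,3-trans series, and the chiral anion may discriminate the two faces poorly. The fallback builds the upper ring C by known reactions only, again after the lower ring C. It sets out from alkyne 10 and aldehyde 2 and comes back to the route at sulfide 15. Hydroboration of 10 with catecholborane and hydrolysis would give (E)-2-[3,4-bis(benzyloxy)phenyl]ethenylboronic acid F1. Amine-catalysed (Bn2NH, dioxane, 90 °C) Petasis-type condensation of F1 with 2 and oxa-6π ring closure would give racemic 7,8-bis(benzyloxy)-2-[3,4-bis(benzyloxy)phenyl]-2H-chromene F2. Copper-catalysed enantioselective hydroboration with kinetic resolution (CuCl, chiral bisphosphine, B2pin2, NaOt-Bu, MeOH, THF) would give the 2,3-trans 3-(pinacolboryl)flavan F3, and NaBO3 oxidation the (2R,3S)-7,8-bis(benzyloxy)-2-[3,4-bis(benzyloxy)phenyl]chroman-3-ol F4. Dess–Martin oxidation would give the (2R)-chroman-3-one F5, and LiBH(s-Bu)3 at −78 °C, attacking opposite to the 2-aryl group, the (2R,3R)-cis alcohol F6. Benzoylation (BzCl, pyridine) would give the (2R,3R)-benzoate F7. DDQ in CH2Cl2/MeOH would oxidise C4 to the 3,4-trans 4-methoxy ether F8, the C4 epimer of 14, which under the conditions of step 8 converges on 15.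

**Step 4.** Enantiofacial discrimination by the chiral acid may be insufficient in the first use of the cycloaddition. The fallback sets out from 2 and 5 and comes back at 8. The same three components are combined with the achiral Lewis acid Sc(OTf)3, the racemic variant of this chroman synthesis. The racemate is then resolved by preparative chromatography on a chiral stationary phase with supercritical CO2; the wanted enantiomer is 8 and the unwanted one is the enantiomer of 8 F9.

**Step 11.** Over-reduction may occur: once the phenols are free, the benzylic C4–O bond of the lower unit may be cleaved by hydrogenolysis. The fallback reverses the order of deprotection; it sets out from 16 and comes back at the target 18. Hydrogenolysis (H2, Pd(OH)2/C, EtOAc/MeOH) is run on 16 itself, so that the 3-benzoate next to C4 withdraws electron density from the benzylic C–O bond while the eight benzyl groups are lost. This would give the dibenzoate of the target F10. The two esters are then removed under oxygen-free conditions (K2CO3, degassed MeOH, 0 °C, then AcOH).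

Further compounds
F1 | step 7 | (E)-2-[3,4-bis(benzyloxy)phenyl]ethenylboronic acid | OB(O)/C=C/c1ccc(OCc2ccccc2)c(OCc2ccccc2)c1
F2 | step 7 | racemic 7,8-bis(benzyloxy)-2-[3,4-bis(benzyloxy)phenyl]-2H-chromene | C1(c2ccc(OCc3ccccc3)c(OCc3ccccc3)c2)C=Cc2ccc(OCc3ccccc3)c(OCc3ccccc3)c2O1
F3 | step 7 | 2,3-trans 2-{(2S)-7,8-bis(benzyloxy)-2-[3,4-bis(benzyloxy)phenyl]chroman-3-yl}-4,4,5,5-tetramethyl-1,3,2-dioxaborolane | C1c2ccc(OCc3ccccc3)c(OCc3ccccc3)c2O[C@H](c2ccc(OCc3ccccc3)c(OCc3ccccc3)c2)[C@H]1B1OC(C)(C)C(C)(C)O1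
F4 | step 7 | (2R,3S)-7,8-bis(benzyloxy)-2-[3,4-bis(benzyloxy)phenyl]chroman-3-ol | C1c2ccc(OCc3ccccc3)c(OCc3ccccc3)c2O[C@H](c2ccc(OCc3ccccc3)c(OCc3ccccc3)c2)[C@H]1O
F5 | step 7 | (2R)-7,8-bis(benzyloxy)-2-[3,4-bis(benzyloxy)phenyl]chroman-3-one | C1c2ccc(OCc3ccccc3)c(OCc3ccccc3)c2O[C@H](c2ccc(OCc3ccccc3)c(OCc3ccccc3)c2)C1=O
F6 | step 7 | (2R,3R)-7,8-bis(benzyloxy)-2-[3,4-bis(benzyloxy)phenyl]chroman-3-ol | C1c2ccc(OCc3ccccc3)c(OCc3ccccc3)c2O[C@H](c2ccc(OCc3ccccc3)c(OCc3ccccc3)c2)[C@@H]1O
F7 | step 7 | (2R,3R)-7,8-bis(benzyloxy)-2-[3,4-bis(benzyloxy)phenyl]chroman-3-yl benzoate | C1c2ccc(OCc3ccccc3)c(OCc3ccccc3)c2O[C@H](c2ccc(OCc3ccccc3)c(OCc3ccccc3)c2)[C@@H]1OC(=O)c1ccccc1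
F8 | step 7 | (2R,3R,4S)-7,8-bis(benzyloxy)-2-[3,4-bis(benzyloxy)phenyl]-4-methoxychroman-3-yl benzoate (3,4-trans) | CO[C@H]1c2ccc(OCc3ccccc3)c(OCc3ccccc3)c2O[C@H](c2ccc(OCc3ccccc3)c(OCc3ccccc3)c2)[C@@H]1OC(=O)c1ccccc1
F9 | step 4 | (2S,3S,4S)-4,7,8-tris(benzyloxy)-2-[4-(benzyloxy)phenyl]chroman-3-yl benzoate | c1ccccc1COc1ccc([C@@H]2Oc3c(ccc(OCc4ccccc4)c3OCc3ccccc3)[C@H](OCc3ccccc3)[C@@H]2OC(=O)c2ccccc2)cc1
F10 | step 11 | dibenzoate of the target (upper 3-O-benzoate and lower 3-O-benzoate, all other hydroxyls free) | Oc1ccc([C@H]2Oc3c(cc([C@H]4c5ccc(O)c(O)c5O[C@H](c5ccc(O)c(O)c5)[C@@H]4OC(=O)c4ccccc4)c(O)c3O)[C@@H](O)[C@H]2OC(=O)c2ccccc2)cc1
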